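**On the bench.** If you take over this flask, expect a slow reaction. The substrate sits in the first phase, the reagent in the second, and target builds up.

| flask | substrate | reagent in the second phase | remark | time | volume of the second phase over the first |
|---|---|---|---|---|---|
| violet | 13 mM | 1.2 equiv | run made earlier |  |  |
| ochre | 13 mM | 5 equiv | run made earlier |  |  |
| red | 20 mM | 2.5 equiv | run made earlier |  |  |
| flask | 13 mM | 2.50 equiv |  | 12 h | 0.50 |

- violet (time / h: target / %, substrate / %): 0.833: 0.5, 97.7; 1.33: 1.8, 97.4; 2.00: 2.0, 98.4; 2.50: 2.3, 96.1; 4.00: 2.7, 95.4; 6.00: 5.7, 92.8; 10.0: 9.7, 90.0
- ochre (time / h: target / %, substrate / %): 0.833: 2.1, 98.5; 1.33: 4.6, 95.0; 2.00: 8.2, 92.4; 2.50: 7.3, 89.5; 4.00: 11.6, 85.5; 6.00: 18.7, 79.3; 10.0: 25.1, 67.0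
- red (time / h: target / %, substrate / %): 0.833: 1.0, 98.3; 2.50: 7.9, 91.7; 4.00: 10.4, 88.6; 6.00: 15.6, 83.5; 10.0: 22.0, 74.6

(each reading ± 1 percentage point)

- in the second phase: reagent in the second phase; everything else is in the first
- charges count per volume of the first phase; a concentration in a rate is the amount of a species over the volume of its own phase; every rate counts per litre of the first phase
- the earlier runs were read with a standard deviation of 1 percentage point
- the earlier runs hold the two phases in the same ratio of volumes as the flask asked about

- the target standing at 12 h, as a percentage of the substrate charged
- the change that raises the amount of target at 12 h, in percent of the substrate charged most ("none" if none brings more than 2 percentage points) (dusk / winter / none)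
- amount of target at 12 h, in percent of the substrate charged, after winter

- dusk: doubling the amount of reagent in the second phase, all else as stated
- winter: doubling the transfer coefficient of the reagent in the second phase, all else as stated

**Our reckoning.** The ochre run left 67.0% of its substrate at 10.0 h. So 0.616 /M/h is our exposure constant: logarithmic substrate loss per hour and per concentration of reagent charged. It is read at the flask's phase ratio. Taking the rate as pseudo-first-order and integrating gives a substrate share of exp(−x), where x is the constant times reagent charged times time. The red run reads 74.6% substrate at 10.0 h against 73.5% reckoned.

**When you return.** Here x is 0.240. The ochre balance misses 7.9 percentage points at its last reading, and we read that as target being consumed. We let it go at the substrate's constant, which gives x·exp(−x), or 18.9% target.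

**Leave the stirring.** The ochre run reads 89.5% substrate at 2.50 h against 90.5% reckoned, so we see no lag beyond the scatter. Doubling the reagent in the second phase gives us 29.7% target by the same reckoning.

**The forecast.** It says 19% (16.5% to 21.5%), prefers dusk, and gives 20.5% (18% to 26%) after winter: “Doubling transfer only shortens a small early lag”.

**The flask.** It gives 18.3% target and 78% substrate, against 78.7% reckoned. Dusk adds 9.1 points, winter 0.14 points, reaching 18.4%.

    reagent in the reaction phase ⇌ reagent in the second phase, rate k1*([reagent in the reaction phase] - [reagent in the second phase]/K1) per volume of the first phase (partition coefficient = 11.0, kL = 0.0800 /min)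
    substrate + reagent in the reaction phase → target (k = 0.0730 /M/min)
    reagent in the reaction phase + target → over-reaction product (k = 0.100 /M/min)

**One comparison.** The transfer coefficient taken alone gives a half-life of 8.66 min, far shorter than the 12 h of reagent in the reaction phase by reaction with substrate at 0.259 h. In the flask, reagent in the reaction phase stood at 4.91 mM at 1.20 h and 4.46 mM at 12.0 h.

**Second flask.** With 22 mM substrate at the same equivalents, x is 0.407, giving 66.6% substrate and 27.1% target. That flask computes to 67.3% and 24.8%.

The readings are calculated from invented constants; noise was put on by code.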